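**Retrosynthetic overview**
- The last step is Si–O cleavage; before it, ring-closing metathesis at C1=C10 closes the ten-membered carbocycle onto a preformed lactone (lactone ring first, carbocycle second).
- The trans γ-lactone comes from a stereoinvertive lactonisation (C6–O bond, Mitsunobu) of a syn γ-hydroxy acid.
- The hydroxy acid comes from an indium Barbier coupling (C6–C7) of a C1–C6/C15 aldehyde with a C7–C14 allylic bromide acid.
- The bromide comes by cross-metathesis from a branched allylic isobutyrate, made by a new enantioselective allylic C–H isobutyroxylation (C8–O bond; sets C8, which relays to C7).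
- The aldehyde comes from an asymmetric Baeyer–Villiger oxidation of a 4-substituted cyclohexanone (C–O insertion sets C4 and differentiates C1 from C6).

Assumption and atom labels: germacrane numbering is used (C1=C10 ring alkene, C4 bears C15H2OH, C6 carries the lactone oxygen, C7 is the ring-fusion carbon, C8 carries the isobutyrate, C11=C13 is the methylene, C12 the lactone carbonyl, C14 the methyl ester carbon); the target is read as 4S,6R,7S,8R with C2 and C9 cis on the ring alkene, and compounds 1, 7 and 10 are taken as cheap commercial materials.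

**Route**

Step 1
Reactants: 1 4-(hydroxymethyl)cyclohexan-1-one
Product: 2 4-({[tert-butyl(dimethyl)silyl]oxy}methyl)cyclohexan-1-one
Conditions: TBSCl, imidazole, DMF, rt
Reagents that add atoms: tert-butyl(chloro)dimethylsilane (TBSCl), CC(C)(C)[Si](C)(C)Cl
Why: Imidazole-promoted silyl ether formation masks the primary alcohol so that only the C6 hydroxyl is free in the later lactonisation; no stereocenter is formed.

Step 2
Reactants: 2 4-({[tert-butyl(dimethyl)silyl]oxy}methyl)cyclohexan-1-one
Product: 3 (5S)-5-({[tert-butyl(dimethyl)silyl]oxy}methyl)oxepan-2-one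
Conditions: Sc(OTf)3 (5 mol %), chiral N,N′-dioxide ligand (6 mol %), mCPBA (1.2 equiv), EtOAc, −20 °C
Reagents that add atoms: 3-chloroperoxybenzoic acid (mCPBA), O=C(OO)c1cccc(Cl)c1
Why: Asymmetric Baeyer–Villiger desymmetrisation of a prochiral 4-substituted cyclohexanone, in which the chiral Lewis acid selects one of the two enantiotopic migrating CH2 groups of the Criegee intermediate; this sets C4 (S, catalyst enantiomer chosen accordingly) and makes C1 (acyl carbon) and C6 (O-alkyl carbon) different chain ends.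

Step 3
Reactants: 3 (5S)-5-({[tert-butyl(dimethyl)silyl]oxy}methyl)oxepan-2-one
Product: 5 (3S)-3-({[tert-butyl(dimethyl)silyl]oxy}methyl)hept-6-en-1-ol, via hydroxy aldehyde 4 (not isolated)
Conditions: iBu2AlH (1.1 equiv), CH2Cl2, −78 °C; aq. potassium sodium tartrate; crude, then Ph3PCH3Br, KOtBu, THF, 0 °C to rt
Reagents that add atoms: methyltriphenylphosphonium bromide, C[P+](c1ccccc1)(c1ccccc1)c1ccccc1.[Br-]
Why: Half-reduction of the lactone to the hydroxy aldehyde followed by Wittig methylenation turns C1 into the terminal alkene and frees the C6 hydroxyl, leaving C4 untouched.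

Step 4
Reactants: 5 (3S)-3-({[tert-butyl(dimethyl)silyl]oxy}methyl)hept-6-en-1-ol
Product: 6 (3S)-3-({[tert-butyl(dimethyl)silyl]oxy}methyl)hept-6-enal
Conditions: TEMPO (10 mol %), PhI(OAc)2 (1.1 equiv), CH2Cl2, rt
Reagents that add atoms: none
Why: Oxoammonium (TEMPO) oxidation of the primary alcohol stops at the aldehyde (C6) and leaves the alkene and silyl ether alone.

Step 5
Reactants: 7 methyl 2-(bromomethyl)prop-2-enoate
Product: 8 methyl 2-methylidenehex-5-enoate
Conditions: allylMgBr (1.1 equiv), CuBr·SMe2 (5 mol %), THF, −78 °C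
Reagents that add atoms: allylmagnesium bromide, C=CC[Mg]Br
Why: Copper-catalysed SN2′ allylation of the 2-(bromomethyl)acrylate (both substitution modes give the same product) joins C8–C9 at low temperature without attack on the ester; no stereocenter is formed.

Step 6
Reactants: 8 methyl 2-methylidenehex-5-enoate
Product: 9 methyl (4R)-2-methylidene-4-[(2-methylpropanoyl)oxy]hex-5-enoate
Conditions: Pd(OAc)2 (10 mol %), chiral sulfoxide–oxazoline ligand with a urea side arm (12 mol %), 2,6-dimethyl-1,4-benzoquinone (1.5 equiv), iPrCO2H (2 equiv), toluene, 45 °C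
Reagents that add atoms: 2-methylpropanoic acid (isobutyric acid), CC(C)C(=O)O
Why: Proposed new method: enantioselective branched allylic C–H acyloxylation of an α-olefin, in which electrophilic divalent palladium cleaves the allylic C8–H of the only unactivated terminal alkene (the acrylate alkene is electron-poor and 1,1-disubstituted) to give a π-allylpalladium species held by the chiral bidentate ligand, the urea arm binds isobutyrate by hydrogen bonding and delivers it to the internal allyl terminus on one face (π–σ–π equilibration being faster than C–O bond formation, so the ligand enantiomer fixes 8R), and the quinone reoxidises zerovalent palladium; the closest known reaction type is the palladium/sulfoxide-catalysed branched allylic C–H esterification of terminal alkenes with carboxylic acids (known racemic or with modest ee) together with ligand-controlled asymmetric intramolecular allylic C–H oxidation.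

Step 7
Reactants: 9 methyl (4R)-2-methylidene-4-[(2-methylpropanoyl)oxy]hex-5-enoate, 10 2-(bromomethyl)prop-2-enoic acid
Product: 11 (2Z,4R)-2-(bromomethyl)-6-(methoxycarbonyl)-4-[(2-methylpropanoyl)oxy]hepta-2,6-dienoic acid
Conditions: 10 (4 equiv), second-generation Hoveyda–Grubbs catalyst (7 mol %), CH2Cl2, 40 °C
Reagents that add atoms: none
Why: Cross-metathesis in which the monosubstituted alkene of 9 loads the ruthenium carbene and couples with the 1,1-disubstituted acrylic acid used in excess, giving the trisubstituted C7=C11 alkene in its thermodynamic geometry (C8 trans to the carboxyl group, Z by CIP because CH2Br outranks CO2H); C8 is untouched.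

Step 8
Reactants: 6 (3S)-3-({[tert-butyl(dimethyl)silyl]oxy}methyl)hept-6-enal, 11 (2Z,4R)-2-(bromomethyl)-6-(methoxycarbonyl)-4-[(2-methylpropanoyl)oxy]hepta-2,6-dienoic acid
Product: 12 (3S,4S,6S)-6-({[tert-butyl(dimethyl)silyl]oxy}methyl)-4-hydroxy-3-{(1R)-4-methoxy-3-methylidene-1-[(2-methylpropanoyl)oxy]-4-oxobutyl}-2-methylidenedec-9-enoic acid
Conditions: In powder (2 equiv), THF/H2O 1:1, rt; work-up at pH 5, 0 °C
Reagents that add atoms: none
Why: Indium-mediated Barbier 2-carboxyallylation in which the (Z)-allylindium reacts at its γ-carbon C7 through a closed chair transition state (aldehyde chain equatorial, C8 axial) to give the syn C6/C7 adduct, while the aldehyde adds to the face of C7 anti to the C9 chain of the A(1,3)-minimised C8 rotamer (C8–H in the alkene plane, acyloxy group outside), which sets 7S from 8R; C6 is formed on purpose with the configuration opposite to the target (6S).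

Step 9
Reactants: 12 (3S,4S,6S)-6-({[tert-butyl(dimethyl)silyl]oxy}methyl)-4-hydroxy-3-{(1R)-4-methoxy-3-methylidene-1-[(2-methylpropanoyl)oxy]-4-oxobutyl}-2-methylidenedec-9-enoic acid
Product: 13 methyl (4R)-4-[(2R,3S)-2-[(2S)-2-({[tert-butyl(dimethyl)silyl]oxy}methyl)hex-5-en-1-yl]-4-methylidene-5-oxooxolan-3-yl]-2-methylidene-4-[(2-methylpropanoyl)oxy]butanoate
Conditions: PPh3 (1.5 equiv), DIAD (1.5 equiv), THF (0.01 M), 0 °C
Reagents that add atoms: none
Why: Mitsunobu lactonisation, in which the activated C6 oxygen is displaced by the C12 carboxylate in a 5-exo SN2 reaction with clean inversion, converts 6S into 6R and closes the α-methylene γ-lactone with C5 and C8 trans.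

Step 10
Reactants: 13 methyl (4R)-4-[(2R,3S)-2-[(2S)-2-({[tert-butyl(dimethyl)silyl]oxy}methyl)hex-5-en-1-yl]-4-methylidene-5-oxooxolan-3-yl]-2-methylidene-4-[(2-methylpropanoyl)oxy]butanoate
Product: 14 methyl (3aS,4R,6E,10S,11aR)-10-({[tert-butyl(dimethyl)silyl]oxy}methyl)-3-methylidene-4-[(2-methylpropanoyl)oxy]-2-oxo-2,3,3a,4,5,8,9,10,11,11a-decahydrocyclodeca[b]furan-6-carboxylate
Conditions: second-generation Hoveyda–Grubbs catalyst (15 mol %, in portions), 1,4-benzoquinone (10 mol %), toluene (1 mM), 80 °C
Reagents that add atoms: none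
Why: Ring-closing metathesis between the C1 terminal alkene and the C10 acrylate alkene, pre-organised by the trans lactone, gives the ten-membered ring with C2 and C9 cis (6E by CIP), the geometry favoured both by the medium ring and by 2-alkylidene esters, while the lactone methylene cannot cyclise without forming a bridgehead alkene.

Step 11
Reactants: 14 methyl (3aS,4R,6E,10S,11aR)-10-({[tert-butyl(dimethyl)silyl]oxy}methyl)-3-methylidene-4-[(2-methylpropanoyl)oxy]-2-oxo-2,3,3a,4,5,8,9,10,11,11a-decahydrocyclodeca[b]furan-6-carboxylate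
Product: 15 methyl (3aS,4R,6E,10S,11aR)-10-(hydroxymethyl)-3-methylidene-4-[(2-methylpropanoyl)oxy]-2-oxo-2,3,3a,4,5,8,9,10,11,11a-decahydrocyclodeca[b]furan-6-carboxylate (target)
Conditions: HF·pyridine, THF/pyridine, 0 °C to rt
Reagents that add atoms: none
Why: Fluoride cleavage of the primary silyl ether under mildly acidic, non-nucleophilic conditions frees C15–OH without conjugate addition to the methylene lactone or ester cleavage; no stereocenter is touched.

**Compound list**

1 | 4-(hydroxymethyl)cyclohexan-1-one | O=C1CCC(CO)CC1 | starting material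
2 | 4-({[tert-butyl(dimethyl)silyl]oxy}methyl)cyclohexan-1-one | O=C1CCC(CO[Si](C)(C)C(C)(C)C)CC1 | intermediate
3 | (5S)-5-({[tert-butyl(dimethyl)silyl]oxy}methyl)oxepan-2-one | O=C1CC[C@H](CO[Si](C)(C)C(C)(C)C)CCO1 | intermediate
4 | (4S)-4-({[tert-butyl(dimethyl)silyl]oxy}methyl)-6-hydroxyhexanal (not isolated) | O=CCC[C@H](CO[Si](C)(C)C(C)(C)C)CCO | intermediate
5 | (3S)-3-({[tert-butyl(dimethyl)silyl]oxy}methyl)hept-6-en-1-ol | C=CCC[C@H](CO[Si](C)(C)C(C)(C)C)CCO | intermediate
6 | (3S)-3-({[tert-butyl(dimethyl)silyl]oxy}methyl)hept-6-enal | C=CCC[C@H](CO[Si](C)(C)C(C)(C)C)CC=O | intermediate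
7 | methyl 2-(bromomethyl)prop-2-enoate | C=C(CBr)C(=O)OC | starting material
8 | methyl 2-methylidenehex-5-enoate | C=CCCC(=C)C(=O)OC | intermediate
9 | methyl (4R)-2-methylidene-4-[(2-methylpropanoyl)oxy]hex-5-enoate | COC(=O)C(=C)C[C@@H](OC(=O)C(C)C)C=C | intermediate
10 | 2-(bromomethyl)prop-2-enoic acid | C=C(CBr)C(=O)O | starting material
11 | (2Z,4R)-2-(bromomethyl)-6-(methoxycarbonyl)-4-[(2-methylpropanoyl)oxy]hepta-2,6-dienoic acid | COC(=O)C(=C)C[C@@H](OC(=O)C(C)C)/C=C(\CBr)C(=O)O | intermediate
12 | (3S,4S,6S)-6-({[tert-butyl(dimethyl)silyl]oxy}methyl)-4-hydroxy-3-{(1R)-4-methoxy-3-methylidene-1-[(2-methylpropanoyl)oxy]-4-oxobutyl}-2-methylidenedec-9-enoic acid | C=CCC[C@H](CO[Si](C)(C)C(C)(C)C)C[C@H](O)[C@H](C(=C)C(=O)O)[C@H](OC(=O)C(C)C)CC(=C)C(=O)OC | intermediate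
13 | methyl (4R)-4-[(2R,3S)-2-[(2S)-2-({[tert-butyl(dimethyl)silyl]oxy}methyl)hex-5-en-1-yl]-4-methylidene-5-oxooxolan-3-yl]-2-methylidene-4-[(2-methylpropanoyl)oxy]butanoate | C=CCC[C@H](CO[Si](C)(C)C(C)(C)C)C[C@H]1OC(=O)C(=C)[C@@H]1[C@H](OC(=O)C(C)C)CC(=C)C(=O)OC | intermediate
14 | methyl (3aS,4R,6E,10S,11aR)-10-({[tert-butyl(dimethyl)silyl]oxy}methyl)-3-methylidene-4-[(2-methylpropanoyl)oxy]-2-oxo-2,3,3a,4,5,8,9,10,11,11a-decahydrocyclodeca[b]furan-6-carboxylate | C=C1C(=O)O[C@@H]2C[C@@H](CO[Si](C)(C)C(C)(C)C)CC/C=C(/C(=O)OC)C[C@@H](OC(=O)C(C)C)[C@@H]12 | intermediate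
15 | methyl (3aS,4R,6E,10S,11aR)-10-(hydroxymethyl)-3-methylidene-4-[(2-methylpropanoyl)oxy]-2-oxo-2,3,3a,4,5,8,9,10,11,11a-decahydrocyclodeca[b]furan-6-carboxylate | C=C1C(=O)O[C@@H]2C[C@@H](CO)CC/C=C(/C(=O)OC)C[C@@H](OC(=O)C(C)C)[C@@H]12 | target

**Step count and risks**

Total steps: 11. Longest linear sequence: 8 steps (steps 1–4, then 8–11); the other branch is steps 5–7.

The three steps most likely to fail:

Step 6 (the new enantioselective allylic C–H isobutyroxylation) may give low ee or linear ester. The fallback uses known chemistry, sets out from 7 and comes back at 9. Zn-mediated Barbier reaction of 7 with acrolein (Zn dust, THF/aq. NH4Cl, 0 °C) gives racemic methyl 4-hydroxy-2-methylidenehex-5-enoate F1. Kinetic resolution with Candida antarctica lipase B and vinyl acetate leaves methyl (4R)-4-hydroxy-2-methylidenehex-5-enoate F2 and removes the (S)-enantiomer as methyl (4S)-4-acetoxy-2-methylidenehex-5-enoate F3 (vinyl is the medium group in the Kazlauskas model). F2 is then esterified with isobutyryl chloride and pyridine to give 9.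

Step 7 (cross-metathesis of a hindered allylic ester with a 2-substituted acrylic acid) may be slow or give oligomers through the acrylate end of 9. The fallback replaces metathesis by carbonyl chemistry, sets out from 9 and comes back at 11. Cleavage of the vinyl group with OsO4 (cat.)/NaIO4 and 2,6-lutidine gives methyl (4R)-2-methylidene-4-[(2-methylpropanoyl)oxy]-5-oxopentanoate F4. Morita–Baylis–Hillman reaction with tert-butyl acrylate (DABCO) gives 1-tert-butyl 7-methyl (4R)-3-hydroxy-2,6-dimethylidene-4-[(2-methylpropanoyl)oxy]heptanedioate F5, of which both carbinol epimers serve. PBr3 converts it with allylic transposition into 1-tert-butyl 7-methyl (2Z,4R)-2-(bromomethyl)-6-methylidene-4-[(2-methylpropanoyl)oxy]hept-2-enedioate F6, and CF3CO2H removes the tert-butyl group to give 11.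

Step 10 (ring-closing metathesis to a ten-membered ring with a trisubstituted, ester-bearing alkene) may give dimers or fail to close. The fallback changes the ring-closing bond from C1=C10 to C6–C7, replaces steps 8–10, sets out from 6 and 11 and comes back at 14. Cross-metathesis of the terminal alkene of 6 with the acrylate unit of 11 gives (2Z,4R,6E,10S)-2-(bromomethyl)-10-({[tert-butyl(dimethyl)silyl]oxy}methyl)-6-(methoxycarbonyl)-4-[(2-methylpropanoyl)oxy]-12-oxododeca-2,6-dienoic acid F7. Intramolecular In-mediated Barbier reaction at high dilution closes the carbocycle to 2-[(1S,2R,4E,8S,10S)-8-({[tert-butyl(dimethyl)silyl]oxy}methyl)-10-hydroxy-4-(methoxycarbonyl)-2-[(2-methylpropanoyl)oxy]cyclodec-4-en-1-yl]prop-2-enoic acid F8. Mitsunobu lactonisation with inversion at C6 then gives 14.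

Further compounds
F1 | step 6 | methyl 4-hydroxy-2-methylidenehex-5-enoate (racemic) | C=CC(O)CC(=C)C(=O)OC
F2 | step 6 | methyl (4R)-4-hydroxy-2-methylidenehex-5-enoate | COC(=O)C(=C)C[C@@H](O)C=C
F3 | step 6 | methyl (4S)-4-acetoxy-2-methylidenehex-5-enoate | COC(=O)C(=C)C[C@H](OC(C)=O)C=C
F4 | step 7 | methyl (4R)-2-methylidene-4-[(2-methylpropanoyl)oxy]-5-oxopentanoate | COC(=O)C(=C)C[C@@H](OC(=O)C(C)C)C=O
F5 | step 7 | 1-tert-butyl 7-methyl (4R)-3-hydroxy-2,6-dimethylidene-4-[(2-methylpropanoyl)oxy]heptanedioate (both C3 epimers) | COC(=O)C(=C)C[C@@H](OC(=O)C(C)C)C(O)C(=C)C(=O)OC(C)(C)C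
F6 | step 7 | 1-tert-butyl 7-methyl (2Z,4R)-2-(bromomethyl)-6-methylidene-4-[(2-methylpropanoyl)oxy]hept-2-enedioate | COC(=O)C(=C)C[C@@H](OC(=O)C(C)C)/C=C(\CBr)C(=O)OC(C)(C)C
F7 | step 10 | (2Z,4R,6E,10S)-2-(bromomethyl)-10-({[tert-butyl(dimethyl)silyl]oxy}methyl)-6-(methoxycarbonyl)-4-[(2-methylpropanoyl)oxy]-12-oxododeca-2,6-dienoic acid | O=CC[C@@H](CO[Si](C)(C)C(C)(C)C)CC/C=C(/C(=O)OC)C[C@@H](OC(=O)C(C)C)/C=C(\CBr)C(=O)O
F8 | step 10 | 2-[(1S,2R,4E,8S,10S)-8-({[tert-butyl(dimethyl)silyl]oxy}methyl)-10-hydroxy-4-(methoxycarbonyl)-2-[(2-methylpropanoyl)oxy]cyclodec-4-en-1-yl]prop-2-enoic acid | OC(=O)C(=C)[C@H]1[C@@H](O)C[C@@H](CO[Si](C)(C)C(C)(C)C)CC/C=C(/C(=O)OC)C[C@H]1OC(=O)C(C)C
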